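Its constants are made up; no experiment stands behind them.

Violet carries twice the catalyst of ochre, against the same impurity.

    intermediate → side product (k1 = 0.030 h⁻¹)
    free catalyst + impurity → spent catalyst (k2 = 780 M⁻¹ h⁻¹)
    free catalyst + intermediate → free catalyst + target (k3 = 1.2 M⁻¹ h⁻¹)
    substrate → intermediate (k4 = 0.068 h⁻¹)

- ochre: substrate 1.0 M; free catalyst 3.3 mol%; impurity 26 mM; time 25 h
- violet: substrate 1.0 M; free catalyst 6.6 mol%; impurity 26 mM; time 25 h

- which of these there is most of at the end, counted by the substrate in it, ochre (target / intermediate / side product / substrate)
- which of these there is most of at the end, counted by the substrate in it, violet (target / intermediate / side product / substrate)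
- the largest of these amounts at the end, in percent of the substrate charged, ochre
- the largest of these amounts at the end, in percent of the substrate charged, violet

At the bench I would say that twice the catalyst gives twice the catalysed rate. That rule needs the impurity to be a small part of the catalyst, so I divide one charge by the other. The ratio is 78.8% in ochre and 39.4% in violet, and neither is a small part. Even the 7.00 mM of catalyst in excess in ochre removes impurity at a pseudo-first-order 5.46 h⁻¹, far faster than the 0.068 h⁻¹ of substrate conversion. So I take the working catalyst as charge minus impurity: 7.00 mM in ochre and 40.0 mM in violet, a factor of 5.71.

Intermediate stands in both of its exits, so while the working catalyst stays constant, dividing one rate by the other removes intermediate, and time with it. In violet the branch ratio, or selectivity factor, which is the catalysed constant times working catalyst over the uncatalysed constant, is 1.60. In ochre it is 0.280.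

Substrate conversion holds no catalyst, so I reckon 18.3% of substrate left in both flasks. Treating intermediate as the middle of a first-order chain, I get 46.0% in ochre and 27.5% in violet. The branch ratio divides the rest. For ochre I reckon 27.9% side product, less than its intermediate. For violet I reckon 33.4% target, more than its intermediate.

The forecast says “doubling the loading gives nearly six times the working catalyst”. It names intermediate at 46% for ochre and target at 33% for violet.

The simulation gives intermediate at 46.0% in ochre and target at 33.4% in violet. Target over side product reads 0.280 in ochre and 1.60 in violet, beside branch ratios of 0.280 and 1.60. The violet charge read at 4.0 d still holds 0.146% substrate and 0.613% intermediate. Its branch ratio of 1.60 sends 61.5% of what has passed through intermediate to target, which reckons to 61.1%. That flask reads 61.1% target and 38.2% side product.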